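## Structural features

The target is a bridged diaryl ether with two benzene rings. Ring A is 1,3,5-trisubstituted: one hydroxyl, the ether oxygen, and one end of a saturated fourteen-carbon chain. Ring B carries the ether oxygen, the other chain end on the adjacent carbon, one hydroxyl on the other carbon adjacent to the ether carbon, and one hydroxyl para to the ether carbon. The oxygen bridge and the chain together close a 20-membered ring that spans ring A meta and ring B ortho. There is no stereocentre and no non-aromatic double bond, so no stereocentres stand next to each other and nothing stereochemical has to be set.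

The fragile part is ring B. It is a 1,2,4-trioxygenated arene with a free hydroxyl para to the ether oxygen, so its phenoxide oxidises readily in air; in acid the phenols are robust. The real difficulty is the diaryl ether bond. Its ring B carbon sits between two ortho substituents (hydroxyl and alkyl) on an electron-rich ring, the worst case for nucleophilic aromatic substitution or copper coupling, and it must coexist with a 20-membered ring closure.

The key step exploits the substitution pattern of ring B. The ether carbon and the alkyl carbon are the two carbons of an aryl enol ether C=C bond that already lies in the macrocycle. The other four atoms, C(OH)–CH–C(OH)–CH, are carbon monoxide plus the three carbons of a propargylic acetate. The hydroxyl beside the ether carbon is the CO oxygen and the para hydroxyl is the migrated acetate.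

## Logic of the disconnections

**21 to 20.** The two acyl C–O bonds are cut, one on ring A and one on ring B. These acetates are what the ring-forming step and its precursor carry anyway, so the whole end game is a single deprotection. The demand is a medium in which ring B is not oxidised, hence acid-catalysed methanolysis and not a basic one.

**20 to 16 and 17.** In ring B the two C–C bonds of the hydroxyl-bearing carbon next to the ether carbon are cut, and the para oxygen is returned to the neighbouring CH as a propargylic acetate. This removes ring B and turns the crowded diaryl ether into an unhindered aryl vinyl ether. The gain is one ring, two C–C bonds and the full oxygenation pattern of ring B, with the macrocycle unchanged. The demands are a 1,2- and not a 1,3-acyloxy shift, capture of the carbene by 17 before other closures, and an acetate in 16 that does not ionise, since it is allylic to an enol ether. Ring A is therefore carried as an acetate and not as an alkyl ether: it is inductively withdrawing, is installed with the migrating acetate and leaves with the ring B acetate.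

**16 to 15.** Two acetyl C–O bonds are cut. One reagent installs the migrating group and the ring A spectator group, and the forward step must stay basic.

**15 to 13 and 14.** The bond between the carbinol carbon and the alkyne is cut, an alkynyl anion addition to an aldehyde that brings in two ring B carbons. The forward step must add to the carbonyl of a β-aryloxy enal without substitution at the β-carbon, and the free phenol costs one equivalent of 14.

**13 to 12 to 11.** No skeletal bond is cut; the oxidation level at the future ring B CH is adjusted. The ester in 11 is kept because it activates the ether-forming step. The forward steps need a clean 1,2-reduction and an oxidant that ignores a phenol.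

**11 to 9 (through 10).** The vinyl C–O bond is cut, which opens the 20-membered ring. Addition–elimination at a β-sulfonyloxy acrylate is far easier than any C–O bond formation at the hindered ring B carbon, and it makes the ether and the macrocycle together. The two ring A oxygens are equivalent at this stage, so no desymmetrisation is needed, and the unused oxygen is the future ring A hydroxyl. The phenols must appear only after the sulfonate is in place, so they are silyl ethers cleaved by fluoride in the same flask, at high dilution.

**9 to 8 to 6.** The O–S bond and then the bond from the α-carbon to the formyl carbon are cut, leaving a plain ester. The formyl carbon, supplied by a formate ester, becomes the ether carbon of ring B. The forward steps need a crossed Claisen condensation that spares the aryl silyl ethers and a sulfonylation of the enol oxygen.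

**6 to 2 and 4 (through 5).** The aryl–CH2 bond is cut, giving a bromo ester and a symmetric aryl bromide. The forward step needs an organometallic that tolerates the ester, hence zinc.

**2 to 1, and 4 to 3.** The ester O–CH3 bond and the two O–Si bonds are cut, simple derivatisations of commercial compounds.

## Other disconnections considered

**Alternative 1:** The cut is the bond between chain carbons 1 and 2, next to ring B. In the forward direction the open-chain 2-aryl-1,3-dithiane A1, which carries a primary bromide at the end of the ring A chain, would be lithiated at the dithiane carbon and alkylated by its own bromide. This would give the macrocyclic dithiane A2; desulfurisation with Raney Ni and cleavage of three methyl ethers would follow.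

- In favour: one formyl group on ring B serves twice, first activating the ring B carbon for ether formation and then, as the dithiane, supplying the acyl anion. Both arenes are bought with their oxygen pattern. The ring closes by an SN2 alkylation with a flexible transition state.
- Against: the ether-forming substitution must occur at a carbon that is ortho and para to methoxy groups and activated by a single formyl group. The lithiated dithiane is a hindered, strongly basic tertiary carbanion next to an ortho aryloxy group. Elimination of the bromide, adventitious protonation at millimolar concentration and ring metalation therefore compete, and an amide base may not deprotonate a 2-aryl dithiane of this electron-rich type completely.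
- Comparison: on structure this plan is the equal or the better of the chosen one, because the ring B pattern is purchased and cannot come out wrong. On mechanism its key step has the firmer precedent, but a carbanion macrocyclisation is less forgiving than the oxygen addition–elimination used for 11. On step economy it needs two end steps, one of them BBr3 on the oxidation-prone triol, against one; the overall count is about the same.

**Alternative 2:** The cut takes ring A apart at two C–C bonds: chain-bearing carbon to the neighbouring CH, and aryloxy carbon to the carbon between the two oxygenated positions. In the forward direction A3, which has a 3-methoxycarbonyl-4-methoxy-2-pyrone at the chain end and an ethynyl ether on the ring B oxygen, would undergo intramolecular [4+2] addition across pyrone C3 and C6. Loss of CO2 would then give the ester-bearing macrocycle A4.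

- In favour: a single step makes ring A, finishes the diaryl ether and closes the macrocycle. On convergence this is better than the chosen plan, which needs a separate ring closure. The ether is again made on an unsaturated carbon and not on a crowded arene, and the polarity of ynol ether and pyrone is matched, so the regiochemistry is as secure as in the chosen plan (equal).
- Against: aryl ethynyl ethers are thermally labile and would have to be made on the doubly ortho-substituted ring B phenol. The 4-methoxy group makes the pyrone a poorer diene, so heat would be needed exactly where the ynol ether decomposes. The cycloaddition is also the 20-membered ring closure, with an unfavourable entropy, so oligomerisation competes. The ester is a spectator that costs hydrolysis and decarboxylation, and three demethylations follow.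
- Comparison: in the chosen plan the arene-forming event is a six-membered closure inside an existing macrocycle and carries no such entropic penalty. The tail is about four steps against one.

**Alternative 3:** The cut is the bond between chain carbons 13 and 14, next to ring A, made by way of sulfur. In the forward direction a chain-end thiol and a ring A benzylic halide would close a 21-membered thioether, and oxidation would give the sulfone A5. The Ramberg–Bäcklund reaction (α-halogenation at the benzylic carbon in the flask, episulfone, loss of SO2) would contract it to the 20-membered (E)-alkene A6. Hydrogenation and three demethylations follow.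

- In favour: thioether formation at high dilution is among the most dependable macrocyclisations and is the equal or the better of the ring closure that gives 11. The contraction is well known for cyclophanes, and the alkene geometry does not matter.
- Against: the hindered diaryl ether must be made first by copper-mediated coupling at the doubly ortho-substituted ring B carbon, so the hardest bond is not addressed. The halogenating basic medium (KOH with a polyhalomethane) meets two electron-rich arenes. Oxidation, contraction, hydrogenation and demethylation all follow the ring closure.
- Comparison: on mechanism the plan is sound and ionic throughout. On structure it leaves the main difficulty where it was. On step economy it is longer after ring closure and ends with BBr3 on the sensitive triol.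

Key step: step 11

Remark on the chemistry: the target is achiral, so 8, 15, 16 and 19 are racemic or transient and need no enantiocontrol. In 11–16 the descriptor E means aryloxy trans to the carbon substituent (ester, CH2OH, CHO or carbinol), i.e. cis to the chain. Compounds 1, 3, 14 (THF solution) and 17 are taken as commercial.

## Route

Step 1
Reactants: 1 16-bromohexadecanoic acid
Product: 2 methyl 16-bromohexadecanoate
Conditions: MeOH, H2SO4 (cat.), reflux
Reagents that add atoms: methanol, CO
Why: Fischer esterification; the primary bromide is inert to acidic methanol, and the ester is needed for the organozinc step and as the enolisable group of step 4.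

Step 2
Reactants: 3 5-bromobenzene-1,3-diol (5-bromoresorcinol)
Product: 4 1-bromo-3,5-bis(tert-butyldimethylsilyloxy)benzene
Conditions: TBSCl (2.3 equiv), imidazole, DMF, rt
Reagents that add atoms: tert-butyldimethylsilyl chloride, CC(C)(C)[Si](C)(C)Cl
Why: Imidazole-assisted silylation of both phenols; the bis-silyl ether keeps the two ring A oxygens equivalent and can be removed by fluoride in the flask of step 6.

Step 3
Reactants: 2 methyl 16-bromohexadecanoate; 4 1-bromo-3,5-bis(tert-butyldimethylsilyloxy)benzene
Product: 6 methyl 16-[3,5-bis(tert-butyldimethylsilyloxy)phenyl]hexadecanoate, via (16-methoxy-16-oxohexadecyl)zinc bromide 5 (not isolated)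
Conditions: 2, Zn dust, I2 (5 mol %), DMA, 80 °C; then 4, Pd(OAc)2 (2 mol %), SPhos (4 mol %), THF, 50 °C
Reagents that add atoms: none
Why: Zinc insertion into the primary bromide followed by Negishi coupling with the aryl bromide; the alkylzinc tolerates the ester and the silyl ethers, and the bulky biarylphosphine on palladium favours reductive elimination over β-hydride elimination.

Step 4
Reactants: 6 methyl 16-[3,5-bis(tert-butyldimethylsilyloxy)phenyl]hexadecanoate
Product: 8 methyl 16-[3,5-bis(tert-butyldimethylsilyloxy)phenyl]-2-formylhexadecanoate (racemic; partly enolised), via lithium ester enolate 7 (not isolated)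
Conditions: LiN(i-Pr)2 (2.2 equiv), THF, −78 °C; HCO2Me (5 equiv), −78 to −20 °C; AcOH
Reagents that add atoms: methyl formate, COC=O
Why: Crossed Claisen condensation of the lithium enolate with a non-enolisable formate that carries the same alkoxide as the ester, so no transesterification arises; deprotonation of the β-formyl ester as it forms drives the reaction, and the low temperature should spare the aryl silyl ethers.

Step 5
Reactants: 8 methyl 16-[3,5-bis(tert-butyldimethylsilyloxy)phenyl]-2-formylhexadecanoate
Product: 9 methyl (E)-16-[3,5-bis(tert-butyldimethylsilyloxy)phenyl]-2-[(4-methylphenylsulfonyloxy)methylidene]hexadecanoate (sulfonate trans to the ester)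
Conditions: TsCl, N-methylimidazole, Et3N, CH2Cl2, 0 °C
Reagents that add atoms: p-toluenesulfonyl chloride, Cc1ccc(cc1)S(Cl)(=O)=O
Why: O-Sulfonylation of the enol of the α-formyl ester through the N-sulfonylimidazolium salt; with an amine base (no chelating metal) the sulfonate should end up trans to the ester, and either geometry would still serve in step 6.

Step 6
Reactants: 9 methyl (E)-16-[3,5-bis(tert-butyldimethylsilyloxy)phenyl]-2-[(4-methylphenylsulfonyloxy)methylidene]hexadecanoate
Product: 11 methyl (E)-1⁵-hydroxy-2-oxa-1(1,3)-benzenacyclooctadecaphan-3-ene-4-carboxylate (20-membered ring: ring A with free OH, O–CH=C(CO2Me)–(CH2)14), via desilylated caesium phenoxide of the enol tosylate 10 (not isolated)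
Conditions: CsF (6 equiv), DMF (2 mM), 60 °C, slow addition of 9; aq. NH4Cl
Reagents that add atoms: none
Why: Fluoride cleaves both aryl silyl ethers, and the caesium phenoxide closes the ring by vinylic substitution (conjugate addition to the β-sulfonyloxy acrylate, then loss of tosylate). The two phenoxides are equivalent, so only one macrocycle can form and the unused oxygen is recovered as the free phenol. High dilution and the caesium counter-ion favour ring closure, and aryloxy trans to the ester is expected both from retention and as the more stable isomer.

Step 7
Reactants: 11 methyl (E)-1⁵-hydroxy-2-oxa-1(1,3)-benzenacyclooctadecaphan-3-ene-4-carboxylate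
Product: 12 (E)-4-(hydroxymethyl)-2-oxa-1(1,3)-benzenacyclooctadecaphan-3-en-1⁵-ol
Conditions: i-Bu2AlH (4 equiv), CH2Cl2, −78 to −40 °C; aq. potassium sodium tartrate
Reagents that add atoms: none
Why: 1,2-Reduction of the vinylogous carbonate ester to the allylic alcohol (one equivalent of hydride is consumed by the phenol); the tartrate work-up avoids the acid that would ionise a 3-aryloxyallyl alcohol.

Step 8
Reactants: 12 (E)-4-(hydroxymethyl)-2-oxa-1(1,3)-benzenacyclooctadecaphan-3-en-1⁵-ol
Product: 13 (E)-1⁵-hydroxy-2-oxa-1(1,3)-benzenacyclooctadecaphan-3-ene-4-carbaldehyde
Conditions: MnO2 (activated, 20 equiv), CH2Cl2, rt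
Reagents that add atoms: none
Why: MnO2 oxidises allylic alcohols selectively under neutral heterogeneous conditions and should leave the phenol and the enol ether untouched.

Step 9
Reactants: 13 (E)-1⁵-hydroxy-2-oxa-1(1,3)-benzenacyclooctadecaphan-3-ene-4-carbaldehyde; 14 ethynylmagnesium bromide
Product: 15 (E)-4-(1-hydroxyprop-2-yn-1-yl)-2-oxa-1(1,3)-benzenacyclooctadecaphan-3-en-1⁵-ol (racemic)
Conditions: HC≡CMgBr (3.5 equiv), THF, −78 to 0 °C; aq. NH4Cl
Reagents that add atoms: none
Why: Carbonyl addition of an alkynyl Grignard reagent, which attacks β-alkoxy enals at the carbonyl carbon and not at the β-carbon at low temperature; the first equivalent deprotonates the phenol. The carbinol centre forms without control as a racemate, which is immaterial because step 11 converts it into an arene CH.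

Step 10
Reactants: 15 (E)-4-(1-hydroxyprop-2-yn-1-yl)-2-oxa-1(1,3)-benzenacyclooctadecaphan-3-en-1⁵-ol
Product: 16 (E)-4-(1-acetoxyprop-2-yn-1-yl)-2-oxa-1(1,3)-benzenacyclooctadecaphan-3-en-1⁵-yl acetate (racemic)
Conditions: Ac2O (3 equiv), Et3N, DMAP (cat.), CH2Cl2, 0 °C
Reagents that add atoms: acetic anhydride, CC(=O)OC(C)=O
Why: DMAP-catalysed acylation of the propargylic alcohol and the phenol in one operation, which supplies the migrating group for step 11 and an electron-withdrawing ring A spectator that tempers the donor strength of the enol ether oxygen; the basic medium avoids ionisation of the acetate.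

Step 11
Reactants: 16 (E)-4-(1-acetoxyprop-2-yn-1-yl)-2-oxa-1(1,3)-benzenacyclooctadecaphan-3-en-1⁵-yl acetate; 17 carbon monoxide
Product: 20 3⁶-hydroxy-2-oxa-1(1,3),3(1,2)-dibenzenacycloheptadecaphane-1⁵,3⁴-diyl diacetate (ring B: free OH next to the ether carbon, acetate para to it; ring A acetate), via dienylketene 18 (not isolated), via 6-aryloxycyclohexa-2,4-dienone 19 (not isolated)
Conditions: [Rh(CO)2Cl]2 (5 mol %), CO (10 bar), ClCH2CH2Cl, 70 °C
Reagents that add atoms: none
Why: Monovalent rhodium binds the terminal alkyne of 16, the acetate carbonyl oxygen attacks the internal alkyne carbon, and the 1,2-acyloxy shift through a dioxolenium ion gives a rhodium vinylcarbene conjugated with the enol ether. CO inserts into the Rh=C bond to give the dienylketene 18, with the ketene and the enol ether cis on the central C=C bond. A thermal disrotatory six-electron electrocyclisation then joins the CO carbon to the aryloxy-bearing carbon, so ring B closes as a six-membered ring in a pericyclic mode (a rhodacyclohexadiene that inserts CO and reductively eliminates would give the same dienone), and 19 tautomerises to the phenol 20. The closest known reaction type is the rhodium-catalysed carbonylative [5+1] benzannulation of 3-acyloxy-1,4-enynes to resorcinol monoesters, applied here to an enyne whose alkene terminus bears an aryloxy group. No stereocentre is formed, and the carbinol centre of 16 and the enol ether geometry are both erased. The step needs the 1,2- over the 1,3-acyloxy shift, which the terminal alkyne secures, and CO capture over five-membered (Rautenstrauch-type) closure of the vinylcarbene, which the CO pressure secures. The aryloxy group points outward at the triene terminus and both alkene carbons are already cis in the 20-membered ring, so the closure should be neither hindered nor strained. The ring A acetate is a spectator, and any acyl scrambling would be harmless because step 12 removes every acetate.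

Step 12
Reactants: 20 3⁶-hydroxy-2-oxa-1(1,3),3(1,2)-dibenzenacycloheptadecaphane-1⁵,3⁴-diyl diacetate
Product: 21 2-oxa-1(1,3),3(1,2)-dibenzenacycloheptadecaphane-1⁵,3⁴,3⁶-triol (target)
Conditions: HCl (1.25 M in MeOH, degassed), 40 °C
Reagents that add atoms: none
Why: Acid-catalysed transesterification of both aryl acetates to methyl acetate; acid is chosen over base because the ring B phenoxide is easily oxidised in air, and the diaryl ether and the chain are inert.

## Compound list

1 | 16-bromohexadecanoic acid | OC(=O)CCCCCCCCCCCCCCCBr | starting material
2 | methyl 16-bromohexadecanoate | COC(=O)CCCCCCCCCCCCCCCBr | intermediate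
3 | 5-bromobenzene-1,3-diol | Oc1cc(O)cc(Br)c1 | starting material
4 | 1-bromo-3,5-bis(tert-butyldimethylsilyloxy)benzene | CC(C)(C)[Si](C)(C)Oc1cc(Br)cc(O[Si](C)(C)C(C)(C)C)c1 | intermediate
5 | (16-methoxy-16-oxohexadecyl)zinc bromide | COC(=O)CCCCCCCCCCCCCCC[Zn]Br | intermediate
6 | methyl 16-[3,5-bis(tert-butyldimethylsilyloxy)phenyl]hexadecanoate | COC(=O)CCCCCCCCCCCCCCCc1cc(O[Si](C)(C)C(C)(C)C)cc(O[Si](C)(C)C(C)(C)C)c1 | intermediate
7 | lithium enolate of 6 | COC(O[Li])=CCCCCCCCCCCCCCCc1cc(O[Si](C)(C)C(C)(C)C)cc(O[Si](C)(C)C(C)(C)C)c1 | intermediate
8 | methyl 16-[3,5-bis(tert-butyldimethylsilyloxy)phenyl]-2-formylhexadecanoate (racemic) | COC(=O)C(C=O)CCCCCCCCCCCCCCc1cc(O[Si](C)(C)C(C)(C)C)cc(O[Si](C)(C)C(C)(C)C)c1 | intermediate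
9 | methyl (E)-16-[3,5-bis(tert-butyldimethylsilyloxy)phenyl]-2-[(4-methylphenylsulfonyloxy)methylidene]hexadecanoate | COC(=O)/C(CCCCCCCCCCCCCCc1cc(O[Si](C)(C)C(C)(C)C)cc(O[Si](C)(C)C(C)(C)C)c1)=C/OS(=O)(=O)c1ccc(C)cc1 | intermediate
10 | methyl (E)-16-(3,5-dihydroxyphenyl)-2-[(4-methylphenylsulfonyloxy)methylidene]hexadecanoate (present as its caesium phenoxide) | COC(=O)/C(CCCCCCCCCCCCCCc1cc(O)cc(O)c1)=C/OS(=O)(=O)c1ccc(C)cc1 | intermediate
11 | methyl (E)-1⁵-hydroxy-2-oxa-1(1,3)-benzenacyclooctadecaphan-3-ene-4-carboxylate | Oc1cc2cc(c1)O/C=C(/C(=O)OC)CCCCCCCCCCCCCC2 | intermediate
12 | (E)-4-(hydroxymethyl)-2-oxa-1(1,3)-benzenacyclooctadecaphan-3-en-1⁵-ol | Oc1cc2cc(c1)O/C=C(/CO)CCCCCCCCCCCCCC2 | intermediate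
13 | (E)-1⁵-hydroxy-2-oxa-1(1,3)-benzenacyclooctadecaphan-3-ene-4-carbaldehyde | Oc1cc2cc(c1)O/C=C(/C=O)CCCCCCCCCCCCCC2 | intermediate
14 | ethynylmagnesium bromide | C#C[Mg]Br | starting material
15 | (E)-4-(1-hydroxyprop-2-yn-1-yl)-2-oxa-1(1,3)-benzenacyclooctadecaphan-3-en-1⁵-ol (racemic) | Oc1cc2cc(c1)O/C=C(/C(O)C#C)CCCCCCCCCCCCCC2 | intermediate
16 | (E)-4-(1-acetoxyprop-2-yn-1-yl)-2-oxa-1(1,3)-benzenacyclooctadecaphan-3-en-1⁵-yl acetate (racemic) | CC(=O)Oc1cc2cc(c1)O/C=C(/C(OC(C)=O)C#C)CCCCCCCCCCCCCC2 | intermediate
17 | carbon monoxide | [C-]#[O+] | starting material
18 | dienylketene from 16 and 17 (ketene and enol ether cis on the acetoxy-bearing C=C bond, aryloxy outward) | CC(=O)Oc1cc2cc(c1)O/C=C(/C=C(/OC(C)=O)C=C=O)CCCCCCCCCCCCCC2 | intermediate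
19 | 6-aryloxy-3-acetoxy-5-alkylcyclohexa-2,4-dienone fused to the macrocycle (racemic, transient) | CC(=O)Oc1cc2cc(c1)OC1C(=O)C=C(OC(C)=O)C=C1CCCCCCCCCCCCCC2 | intermediate
20 | 3⁶-hydroxy-2-oxa-1(1,3),3(1,2)-dibenzenacycloheptadecaphane-1⁵,3⁴-diyl diacetate | CC(=O)Oc1cc2cc(c1)Oc1c(O)cc(OC(C)=O)cc1CCCCCCCCCCCCCC2 | intermediate
21 | 2-oxa-1(1,3),3(1,2)-dibenzenacycloheptadecaphane-1⁵,3⁴,3⁶-triol | Oc1cc2cc(c1)Oc1c(O)cc(O)cc1CCCCCCCCCCCCCC2 | target

## Step count and least certain steps

Total step count: 12. Longest linear sequence: 11 steps (1 to 21 through steps 1 and 3–12; step 2 is the side branch).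

**Step 11 (key step).** The most likely failure is ionisation of the propargylic acetate, helped by the enol ether oxygen, before the alkyne is activated; this would lose the acetate or open the macrocycle. Five-membered closure of the vinylcarbene or catalyst inhibition by the electron-rich alkene could also compete.

The fallback reaches the same dienylketene type without a metal, by a Danheiser benzannulation. It sets out from 13 and returns at 21.
- The phenol of 13 would be silylated (TBSCl, imidazole) to the silyl ether aldehyde F1.
- MeMgBr would give the methyl carbinol F2, and MnO2 the methyl ketone F3.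
- LiN(SiMe3)2 and 2,2,2-trifluoroethyl trifluoroacetate would give the trifluoroacetyl ketone F4.
- Methanesulfonyl azide with Et3N in wet MeCN would give the diazo ketone F5.
- Irradiation of F5 with ethoxyacetylene (CCOC#C) in ClCH2CH2Cl, then warming to 80 °C, should give the ring B ethyl ether F6. The sequence is photochemical Wolff rearrangement, ketene–alkyne [2+2] addition, four-electron ring opening and six-electron closure.
- BBr3 in CH2Cl2 would cleave the ethyl ether and the silyl ether to give 21.

**Step 6.** The most likely failure is attack of the phenoxide on the sulfonyl sulfur, which transfers the tosyl group instead of substituting at the β-carbon. Intermolecular substitution could also occur if desilylation is slower than the addition of 9, giving oligomers.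

The fallback removes the electrophilic sulfur. It sets out from 8 and returns at 11. Vilsmeier chlorination of 8 ((COCl)2, DMF, 2,6-lutidine, CH2Cl2, 0 °C) would give the β-chloroacrylate F7. The same fluoride-triggered closure (CsF, DMF, high dilution) then proceeds by addition–elimination with chloride as leaving group.

**Step 4.** The most likely failure is loss of the aryl silyl groups through attack of lithium methoxide or amide at silicon, or incomplete condensation because proton transfer quenches the enolate.

The fallback changes the protecting groups and the type of Claisen condensation. It sets out from 2 and returns at 11.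
- The zinc reagent 5 made from 2 would be coupled with 1-bromo-3,5-dimethoxybenzene (COc1cc(Br)cc(OC)c1) under the conditions of step 3 to give the dimethoxy ester F8.
- Formylation with TiCl4, Et3N and HCO2Me in CH2Cl2 would give the formyl ester F9.
- Tosylation as in step 5 would give the enol tosylate F10.
- BBr3 (CH2Cl2, −78 to 0 °C) would cleave both methyl ethers to give 10, here isolated as the free bis-phenol.
- Cs2CO3 in DMF at high dilution would then close the ring to 11.

**Step 9.** The most likely failure is conjugate addition–elimination at the β-carbon, which expels the ring A phenoxide and opens the macrocycle. Ionisation of the product during work-up is a second risk.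

The fallback uses a less basic, strictly carbonyl-selective organocerium reagent with a capped alkyne. It sets out from 13 and returns at 15. LiC≡CSiMe3 premixed with CeCl3 (THF, −78 °C) would give the silylated propargylic alcohol F11, and K2CO3 in MeOH would remove the silyl group to give 15.

## Further compounds

F1 | step 11 | (E)-1⁵-(tert-butyldimethylsilyloxy)-2-oxa-1(1,3)-benzenacyclooctadecaphan-3-ene-4-carbaldehyde | CC(C)(C)[Si](C)(C)Oc1cc2cc(c1)O/C=C(/C=O)CCCCCCCCCCCCCC2
F2 | step 11 | (E)-1-[1⁵-(tert-butyldimethylsilyloxy)-2-oxa-1(1,3)-benzenacyclooctadecaphan-3-en-4-yl]ethanol (racemic) | CC(C)(C)[Si](C)(C)Oc1cc2cc(c1)O/C=C(/C(C)O)CCCCCCCCCCCCCC2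
F3 | step 11 | (E)-1-[1⁵-(tert-butyldimethylsilyloxy)-2-oxa-1(1,3)-benzenacyclooctadecaphan-3-en-4-yl]ethanone | CC(C)(C)[Si](C)(C)Oc1cc2cc(c1)O/C=C(/C(C)=O)CCCCCCCCCCCCCC2
F4 | step 11 | (E)-4,4,4-trifluoro-1-[1⁵-(tert-butyldimethylsilyloxy)-2-oxa-1(1,3)-benzenacyclooctadecaphan-3-en-4-yl]butane-1,3-dione | CC(C)(C)[Si](C)(C)Oc1cc2cc(c1)O/C=C(/C(=O)CC(=O)C(F)(F)F)CCCCCCCCCCCCCC2
F5 | step 11 | (E)-2-diazo-1-[1⁵-(tert-butyldimethylsilyloxy)-2-oxa-1(1,3)-benzenacyclooctadecaphan-3-en-4-yl]ethanone | CC(C)(C)[Si](C)(C)Oc1cc2cc(c1)O/C=C(/C(=O)C=[N+]=[N-])CCCCCCCCCCCCCC2
F6 | step 11 | 1⁵-(tert-butyldimethylsilyloxy)-3⁴-ethoxy-2-oxa-1(1,3),3(1,2)-dibenzenacycloheptadecaphan-3⁶-ol | CC(C)(C)[Si](C)(C)Oc1cc2cc(c1)Oc1c(O)cc(OCC)cc1CCCCCCCCCCCCCC2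
F7 | step 6 | methyl 16-[3,5-bis(tert-butyldimethylsilyloxy)phenyl]-2-(chloromethylidene)hexadecanoate (geometric mixture, drawn as E) | COC(=O)/C(CCCCCCCCCCCCCCc1cc(O[Si](C)(C)C(C)(C)C)cc(O[Si](C)(C)C(C)(C)C)c1)=C/Cl
F8 | step 4 | methyl 16-(3,5-dimethoxyphenyl)hexadecanoate | COC(=O)CCCCCCCCCCCCCCCc1cc(OC)cc(OC)c1
F9 | step 4 | methyl 16-(3,5-dimethoxyphenyl)-2-formylhexadecanoate (racemic) | COC(=O)C(C=O)CCCCCCCCCCCCCCc1cc(OC)cc(OC)c1
F10 | step 4 | methyl (E)-16-(3,5-dimethoxyphenyl)-2-[(4-methylphenylsulfonyloxy)methylidene]hexadecanoate | COC(=O)/C(CCCCCCCCCCCCCCc1cc(OC)cc(OC)c1)=C/OS(=O)(=O)c1ccc(C)cc1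
F11 | step 9 | (E)-4-[1-hydroxy-3-(trimethylsilyl)prop-2-yn-1-yl]-2-oxa-1(1,3)-benzenacyclooctadecaphan-3-en-1⁵-ol (racemic) | Oc1cc2cc(c1)O/C=C(/C(O)C#C[Si](C)(C)C)CCCCCCCCCCCCCC2
A1 | alternative 1 | 2-{2-[3-(13-bromotridecyl)-5-methoxyphenoxy]-3,5-dimethoxyphenyl}-1,3-dithiane | COc1cc(CCCCCCCCCCCCCBr)cc(c1)Oc1c(OC)cc(OC)cc1C1SCCCS1
A2 | alternative 1 | tri-O-methyl macrocycle with chain carbon 1 as a 1,3-dithiane | COc1cc2cc(c1)Oc1c(OC)cc(OC)cc1C1(SCCCS1)CCCCCCCCCCCCC2
A3 | alternative 2 | methyl 6-[14-(2-ethynyloxy-3,5-dimethoxyphenyl)tetradecyl]-4-methoxy-2-oxo-2H-pyran-3-carboxylate | COC(=O)C1=C(OC)C=C(CCCCCCCCCCCCCCc2cc(OC)cc(OC)c2OC#C)OC1=O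
A4 | alternative 2 | tri-O-methyl macrocycle with a methyl ester on the ring A carbon between C–OMe and C–OAr | COC(=O)c1c(OC)cc2cc1Oc1c(OC)cc(OC)cc1CCCCCCCCCCCCCC2
A5 | alternative 3 | 21-membered tri-O-methyl benzyl alkyl sulfone | COc1cc2cc(c1)Oc1c(OC)cc(OC)cc1CCCCCCCCCCCCCS(=O)(=O)C2
A6 | alternative 3 | tri-O-methyl macrocycle with an (E) benzylic alkene | COc1cc2cc(c1)Oc1c(OC)cc(OC)cc1CCCCCCCCCCCC/C=C/2
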